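## Analysis of the target

The target is a 24-membered macrocyclic bis-lactam. Spermidine is acylated at N1 and N8 by two (E)-cinnamoyl units whose arenes are joined by a diaryl ether, so the ring runs N8–CO–CH=CH–ring A–O–ring B–CH=CH–CO–N1 and back through the triamine. Ring A, on the four-carbon (N8) arm, is 1,3,4-trisubstituted: the propenamide at C1, the ether oxygen at C3 and a hydrogen sulfate ester on O4. Ring B, on the three-carbon (N1) arm, is para-disubstituted with the ether oxygen at C4'. There is no stereocentre; the only stereochemical elements are the two E double bonds, which are independent of each other and must be kept from light-, thiol- or base-induced isomerization. The sensitive groups are the aryl sulfate monoester (cleaved by acid, so it must come late and be handled as a salt), the basic, nucleophilic and oxidizable secondary amine N4 (it would itself be sulfonated), and the two cinnamamide Michael acceptors. The difficulties are closure of a large ring, correct placement of two almost identical arylpropenoyl arms on an unsymmetrical triamine (sulfated ring on the N8 side), and isolation of a polar inner salt. The strategy rests on the bond between O4' of ring B and C3 of ring A, ortho to O4 of ring A. This 2-aryloxyphenol pattern is what an ortho C–O coupling of two 4-hydroxycinnamoyl phenols would leave, and after such a coupling ring A carries the only free hydroxyl, exactly where the sulfate is needed.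

## Retrosynthetic reasoning

**10 to 9.** The last bond cut is N4–H, traced back to the N4 carbamate of 9. N4 stays masked as a 2-(trimethylsilyl)ethyl carbamate (Teoc) to the end because it must not be sulfonated, oxidized or act as a nucleophile earlier. This carbamate is preferred over acid-labile ones because a fluoride source removes it at neutral to basic pH, where the aryl sulfate monoanion is stable. The forward step only has to avoid acid.

**9 to 8.** The S–O bond of the sulfate is cut next, giving phenol 8. Sulfation comes after ring closure because in 8 the oxygen of ring B is already the ether. The single remaining hydroxyl is the one on ring A, so no phenol protecting group is needed anywhere in the route.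

**8 to 6.** The macrocycle is opened at the diaryl ether, between O4' of ring B and C3 of ring A, leading through dienone 7 to the open bis-phenol 6. The cut is made here, and not at an amide, at N4 or at an alkene, because it removes the only feature that makes the two arms different. Compound 6 carries the same 4-hydroxycinnamoyl group on N1 and N8, so neither the two primary amines of the triamine nor the arenes need differentiation or prefunctionalization. The gain is brevity. The price is that the forward step must make the C–O bond by dehydrogenative coupling of two phenols, ortho on ring A, with ring B as oxygen partner, and within one molecule. The substrate alone does not secure all of these.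

**6 to 4 and 5.** The two amide bonds are cut to diamine 4 and two molecules of acid 5. Both acylations are the same reaction and are run together; the E alkenes and the phenols arrive with 5.

**4 to 1.** The N4 carbamate is traced to spermidine 1 through 3 and 2. The two primary amines are masked as trifluoroacetamides (2), which leaves N4 as the only amine for carbamate formation (3); mild base then frees the primary amines (4).

## Alternatives that were turned down

**Alternative 1:** The amide between the ring B carbonyl and N1 is disconnected to the isomeric 20-membered lactam A2, in which that carbonyl sits on N4 and N1 hangs from N4 as a free 3-aminopropyl group. In the forward direction the primary amine attacks the neighbouring tertiary amide through a six-membered tetrahedral intermediate; the acyl group moves from N4 to N1, the ring grows by four atoms and A1 forms with N4 free.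
- For: the shift is downhill (tertiary amide to secondary amide, smaller ring to larger), the six-membered transition state is entropically cheap, and the sense of the diaryl ether is fixed earlier by conventional aryl ether synthesis. On regiochemical certainty it is stronger than the chosen route.
- Against: A2 is itself a macrocycle that must first be closed. The diaryl ether has to come from prefunctionalized arenes with the ring A oxygen carried as a methoxymethyl ether. The primary amine of A2 can also add in conjugate fashion to either cinnamoyl unit under the basic conditions of acyl transfer. A1 emerges with N4 unprotected, so N4 must be masked again before sulfation and the acetal removed with acid.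
- Comparison: the sequence would be roughly twice as long. The chosen route offers in exchange that ring, diaryl ether and free ring A phenol all arise in one operation from a precursor made in three steps.

**Alternative 2:** The ring is opened at the bond between N4 and the first carbon of the four-carbon chain, giving the open-chain alcohol sulfonamide A4. Forward, the acidic N–H of the 2-nitrobenzenesulfonamide is alkylated by the primary alcohol under Mitsunobu conditions at high dilution to give A3.
- For: sulfonamide alkylation of this kind is among the most dependable ways to close polyamine macrocycles, needs no metal, and the sulfonyl group protects N4 through the sulfation. In reliability of ring closure and in certainty of connectivity it is clearly stronger than the chosen route.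
- Against: A4 already contains the diaryl ether and both amides, so its assembly needs prior diaryl ether formation from prefunctionalized arenes and separate introduction of the two nitrogen chains, about a dozen linear steps. The sulfonyl group must finally be removed with a thiolate, a soft nucleophile that can add to the two cinnamamides. The acetal on ring A again calls for acid.
- Comparison: the chosen route gives up the certainty of the Mitsunobu closure but needs no phenol protection, no thiolate and no differentiated triamine.

**Alternative 3:** The E double bond of the ring B propenamide is cut, leading to A6, which has an aldehyde on ring B and a phosphonoacetamide on N1. Forward, a mild-base Horner–Wadsworth–Emmons reaction at high dilution closes the ring and sets the alkene, giving A5.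
- For: stabilized phosphonates and aryl aldehydes give E alkenes reliably, macrocyclic olefinations of this kind are well established, and the aldehyde-bearing diaryl ether comes from a simple nucleophilic aromatic substitution. A5 carries the same N4 carbamate as 8, so the end game would be the same once the acetal is removed. This is probably the most dependable of the four plans and is stronger than the chosen one on every question of selectivity.
- Against: the two primary amines of 1 must be told apart (phosphonoacetyl on N1, cinnamoyl on N8). The ring A oxygen needs an acetal whose acidic removal endangers the silylethyl carbamate. The count comes to eleven or twelve steps.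
- Comparison: the chosen strategy reaches the same macrocycle in four steps from 1 without differentiating N1 and N8 and without phenol protection. Its weakness, an unprecedented and only partly controlled coupling, is covered by a fallback that uses conventional logic.

Key step: step 4

Remark: the target is drawn as the free sulfuric acid monoester and free amine; it should exist and be isolated as the inner salt (N4 ammonium, aryl sulfate), and 9 is carried as its sodium salt because free aryl hydrogen sulfates hydrolyse autocatalytically.

## Route

Teoc = 2-(trimethylsilyl)ethoxycarbonyl. Ring A is the arene on the N8 arm, ring B the arene on the N1 arm.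

Step 1
Reactants: 1 spermidine
Product: 3 N1,N8-bis(trifluoroacetyl)-N4-Teoc-spermidine, via N1,N8-bis(trifluoroacetyl)spermidine 2 (not isolated)
Conditions: CF3CO2Et (2.1 equiv), MeOH, −78 → 0 °C; then Teoc-OSu (1.1 equiv), Et3N, 0 °C → rt
Reagents that add atoms: ethyl trifluoroacetate, CCOC(=O)C(F)(F)F; N-[2-(trimethylsilyl)ethoxycarbonyloxy]succinimide (Teoc-OSu), C[Si](C)(C)CCOC(=O)ON1C(=O)CCC1=O
Why: Ethyl trifluoroacetate acylates only the two primary amines of a polyamine at low temperature (selective aminolysis of an activated ester), which leaves N4 as the single nucleophile for carbamate formation with the succinimidyl carbonate. The neutral product 3 can be purified on silica, which the free diamine cannot.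

Step 2
Reactants: 3 N1,N8-bis(trifluoroacetyl)-N4-Teoc-spermidine
Product: 4 N4-Teoc-spermidine
Conditions: K2CO3, MeOH/H2O (5:1), rt → 50 °C
Reagents that add atoms: none
Why: Trifluoroacetamides are hydrolysed by mild aqueous carbonate (base cleavage of an activated amide), conditions to which the N4 carbamate is inert.

Step 3
Reactants: 4 N4-Teoc-spermidine; 5 (E)-4-hydroxycinnamic acid (2.1 equiv)
Product: 6 N1,N8-bis[(E)-4-hydroxycinnamoyl]-N4-Teoc-spermidine
Conditions: EDC·HCl, HOBt, DMF, 0 °C → rt
Reagents that add atoms: none
Why: Carbodiimide/HOBt amidation; the primary amines are far better nucleophiles than the phenols toward the activated acid, so 5 can be used unprotected. The E geometry of 5 is carried over unchanged.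

Step 4
Reactants: 6 N1,N8-bis[(E)-4-hydroxycinnamoyl]-N4-Teoc-spermidine
Product: 8 N4-Teoc 24-membered macrocyclic diaryl ether phenol (ring B O4' bonded to ring A C3; ring A 4-OH free), via macrocyclic 6-aryloxycyclohexa-2,4-dienone 7 (not isolated)
Conditions: [Cu(OH)(TMEDA)]2Cl2 (1.1 equiv; TMEDA = Me2NCH2CH2NMe2), CH2Cl2/MeOH (9:1), 0.5 mM, Ar, dark, rt → 40 °C; then aq. Na2H2EDTA
Reagents that add atoms: none
Why: Proposed new method: the two hydroxide ligands of the dimeric divalent-copper reagent deprotonate both phenols of 6 and bind the two phenoxide oxygens side by side on copper; inner-sphere electron transfer (each of the two divalent copper centres takes one electron) gives two copper-associated phenoxyl radicals, the oxygen of ring B bonds to C3 of ring A to give dienone 7, and 7 enolizes to the phenol 8. The closest known reaction types are the copper–amine oxidative C–O coupling of phenols that gives poly(phenylene oxide)s and the enzymatic (cytochrome P450, laccase) or anodic coupling of phenols to diaryl ethers; an intramolecular ortho C–O coupling of two 4-hydroxycinnamoyl amides has not been shown. The 24-membered ring is closed by end-to-end recombination of the two oxidized phenol termini of one chain, favoured by 0.5 mM dilution and by chelation of both termini to one copper unit. No stereocentre results: the sp3 carbon C3 of 7 is lost on enolization and both E alkenes are spectators. Ring closure must beat oligomerization (dilution, chelation), and O-to-ortho-carbon bonding must beat coupling at the side-chain carbon next to the carbonyl, where 4-hydroxycinnamoyl radicals usually react: with both oxygens held on the metal only O and the ortho carbons of the partner ring are within bonding distance and the two side chains point apart, while bonding at the substituted carbon C1 gives a dienone that cannot enolize and can only revert. Ortho–ortho C–C coupling and the reverse sense of C–O coupling (ring A oxygen to ring B carbon) are not excluded by the substrate, whose only bias is the unequal length of its three- and four-carbon arms, so 8 is expected to need chromatographic separation from isomeric macrocycles and proof of its connectivity by HMBC. Stoichiometric divalent copper under argon supplies exactly two electrons, which should protect the more electron-rich phenol of 8 from further oxidation.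

Step 5
Reactants: 8 N4-Teoc 24-membered macrocyclic diaryl ether phenol
Product: 9 sodium salt of the ring A O4-sulfate of 8
Conditions: SO3·pyridine (5 equiv), pyridine, rt → 40 °C; then aq. NaHCO3 (pH 8), C18 desalting
Reagents that add atoms: sulfur trioxide–pyridine complex, O=S(=O)=O.c1ccncc1; sodium hydrogencarbonate, [Na+].OC([O-])=O
Why: O-Sulfonation of a phenol by the sulfur trioxide–pyridine complex; 8 has a single hydroxyl, N4 is a carbamate and the amide nitrogens are not sulfonated under these conditions, so the site is unambiguous. The product is kept at pH 7 or above as its sodium salt because aryl sulfate monoesters hydrolyse in acid.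

Step 6
Reactants: 9 sodium salt of the ring A O4-sulfate of 8
Product: 10 the target (CID124202369), isolated as the inner salt
Conditions: Bu4NF (4 equiv), DMF, rt → 45 °C; then AcOH to pH 6; reversed-phase C18 (H2O/MeCN)
Reagents that add atoms: none
Why: Fluoride-induced β-elimination of the 2-(trimethylsilyl)ethyl carbamate (loss of fluorotrimethylsilane, ethene and CO2) runs without acid, so the aryl sulfate monoanion and the two cinnamamides should survive. Acidification to pH 6 gives the N4 ammonium / aryl sulfate inner salt.

## Compound list

1 | spermidine [N1-(3-aminopropyl)butane-1,4-diamine] | NCCCNCCCCN | starting material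
2 | N1,N8-bis(trifluoroacetyl)spermidine (not isolated) | O=C(NCCCNCCCCNC(=O)C(F)(F)F)C(F)(F)F | intermediate
3 | N1,N8-bis(trifluoroacetyl)-N4-Teoc-spermidine [2-(trimethylsilyl)ethyl N-[3-(trifluoroacetamido)propyl]-N-[4-(trifluoroacetamido)butyl]carbamate] | O=C(NCCCN(C(=O)OCC[Si](C)(C)C)CCCCNC(=O)C(F)(F)F)C(F)(F)F | intermediate
4 | N4-Teoc-spermidine [2-(trimethylsilyl)ethyl N-(3-aminopropyl)-N-(4-aminobutyl)carbamate] | NCCCN(C(=O)OCC[Si](C)(C)C)CCCCN | intermediate
5 | (E)-4-hydroxycinnamic acid | O=C(O)/C=C/c1ccc(O)cc1 | starting material
6 | N1,N8-bis[(E)-4-hydroxycinnamoyl]-N4-Teoc-spermidine | Oc1ccc(cc1)/C=C/C(=O)NCCCN(C(=O)OCC[Si](C)(C)C)CCCCNC(=O)/C=C/c1ccc(O)cc1 | intermediate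
7 | dienone tautomer of 8 (not isolated): ring A is a cyclohexa-2,4-dienone with C4 as carbonyl and sp3 C3 bearing H and the ring B oxygen; C3 configuration undefined and transient | O=C1/C=C/C2=CC(Oc3ccc(cc3)/C=C/C(=O)NCCCN(C(=O)OCC[Si](C)(C)C)CCCCN1)C(=O)C=C2 | intermediate
8 | N4-Teoc 24-membered macrocycle: O4' of the N1-linked (E)-cinnamoyl ring B bonded to C3 of the N8-linked (E)-4-hydroxycinnamoyl ring A, ring A 4-OH free | O=C1/C=C/c2ccc(O)c(c2)Oc2ccc(cc2)/C=C/C(=O)NCCCN(C(=O)OCC[Si](C)(C)C)CCCCN1 | intermediate
9 | sodium salt of the ring A O4-sulfate of 8 | O=C1/C=C/c2ccc(OS(=O)(=O)[O-])c(c2)Oc2ccc(cc2)/C=C/C(=O)NCCCN(C(=O)OCC[Si](C)(C)C)CCCCN1.[Na+] | intermediate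
10 | CID124202369: N4-unprotected 24-membered macrocycle with ring A O4 hydrogen sulfate, both alkenes E | O=C1/C=C/c2ccc(OS(=O)(=O)O)c(c2)Oc2ccc(cc2)/C=C/C(=O)NCCCNCCCCN1 | target

## Step count and least certain steps

Total step count: 6. Longest linear sequence: 6 steps (1 → 3 → 4 → 6 → 8 → 9 → 10).

**Step 4 (key step, the one proposed new method).**
- What may go wrong: coupling through the side-chain carbon next to the carbonyl, the usual course for 4-hydroxycinnamoyl radicals, because spin density there is high. Ortho–ortho C–C coupling and C–O coupling in the reverse sense, because the two arms are nearly identical. Intermolecular coupling. Electron transfer from an acrylamide-substituted phenoxide to amine-ligated divalent copper may also be too slow, leaving 6 unchanged.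
- Fallback (known chemistry; sets out from 1, returns at 8): Spermidine 1 is condensed with one equivalent of aqueous formaldehyde, which ties N1 and N4 into a six-membered aminal and leaves N8 as the only primary amine: 1-(4-aminobutyl)hexahydropyrimidine F1. The ring A acid is made separately from commercial 3,4-dihydroxybenzaldehyde. Allylation of the more acidic 4-hydroxyl (allyl bromide, K2CO3, DMF) gives 4-(allyloxy)-3-hydroxybenzaldehyde F2, and Doebner condensation with malonic acid (pyridine, piperidine) gives (E)-4-(allyloxy)-3-hydroxycinnamic acid F3. F3 is coupled to the primary amine of F1 (EDC·HCl, HOBt) to give amide F4. The ring N–H is then acylated with commercial (E)-4-iodocinnamic acid (EDC·HCl, HOBt) to give the diacyl aminal F5. The aminal is opened with malonic acid in pyridine/ethanol, which takes up the formaldehyde by Knoevenagel condensation, to give the N1,N8-diacyl spermidine F6, and N4 is protected with Teoc-OSu to give F7. Intramolecular Ullmann ether synthesis (CuI, N,N-dimethylglycine, Cs2CO3, 1,4-dioxane, 90 °C, 2 mM) joins the ring A 3-hydroxyl to the iodinated carbon of ring B and closes the 24-membered ring as the allyl ether F8. Allyl transfer catalysed by zerovalent palladium (Pd(PPh3)4, morpholine, THF) frees the ring A phenol and gives 8. In this sequence the sense of the diaryl ether is fixed by which ring carries iodine.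

**Step 3.**
- What may go wrong: O-acylation of the free phenols, giving ester-linked oligomers and incomplete bis-amidation, because the activated acid carries its own nucleophile.
- Fallback (sets out from 5 and 4, returns at 6): 5 is O-acetylated (Ac2O, pyridine) to (E)-4-acetoxycinnamic acid F9 and converted with (COCl)2 and catalytic DMF into the acid chloride F10. F10 acylates both primary amines of 4 (Et3N, CH2Cl2, 0 °C) to give the bis-acetate F11. K2CO3 in MeOH removes the aryl acetates and gives 6.

**Step 5.**
- What may go wrong: incomplete sulfonation of the hindered ortho-aryloxy phenol, and loss of the sulfate by hydrolysis during purification of the charged product.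
- Fallback (sets out from 8, returns at 9): 8 is treated with 2,2,2-trichloroethyl chlorosulfate (Et3N, DMAP, THF) to give the neutral mixed sulfate diester F12, which can be chromatographed on silica. Reductive removal of the trichloroethyl group (Zn, HCO2NH4, MeOH) and exchange to the sodium salt gives 9.

**Step 6.**
- What may go wrong: slow carbamate cleavage that needs heating under basic fluoride conditions, with conjugate addition of the freed amine or erosion of alkene geometry; difficult removal of tetrabutylammonium salts from the inner salt; partial loss of sulfate on acidification.
- Fallback (sets out from 8, returns at 10): the last two operations are exchanged. Bu4NF removes the carbamate from 8 to give the free amine phenol F13, which is purified as an ordinary basic compound. The phenol is then sulfated chemoselectively with a bacterial aryl sulfotransferase and 4-nitrophenyl sulfate as donor in aqueous buffer at pH 8–9, where N4 is protonated and is not a substrate, giving 10 directly.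

## Further compounds

F1 | step 4 | 1-(4-aminobutyl)hexahydropyrimidine | NCCCCN1CNCCC1
F2 | step 4 | 4-(allyloxy)-3-hydroxybenzaldehyde | O=Cc1ccc(OCC=C)c(O)c1
F3 | step 4 | (E)-4-(allyloxy)-3-hydroxycinnamic acid | O=C(O)/C=C/c1ccc(OCC=C)c(O)c1
F4 | step 4 | (E)-3-[4-(allyloxy)-3-hydroxyphenyl]-N-[4-(hexahydropyrimidin-1-yl)butyl]prop-2-enamide | O=C(/C=C/c1ccc(OCC=C)c(O)c1)NCCCCN1CNCCC1
F5 | step 4 | F4 acylated at the ring N–H with (E)-4-iodocinnamoyl (diacyl aminal) | O=C(/C=C/c1ccc(OCC=C)c(O)c1)NCCCCN1CN(C(=O)/C=C/c2ccc(I)cc2)CCC1
F6 | step 4 | N8-[(E)-4-(allyloxy)-3-hydroxycinnamoyl]-N1-[(E)-4-iodocinnamoyl]spermidine | O=C(/C=C/c1ccc(OCC=C)c(O)c1)NCCCCNCCCNC(=O)/C=C/c1ccc(I)cc1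
F7 | step 4 | N4-Teoc derivative of F6 | O=C(/C=C/c1ccc(OCC=C)c(O)c1)NCCCCN(C(=O)OCC[Si](C)(C)C)CCCNC(=O)/C=C/c1ccc(I)cc1
F8 | step 4 | ring A O4-allyl ether of 8 | O=C1/C=C/c2ccc(OCC=C)c(c2)Oc2ccc(cc2)/C=C/C(=O)NCCCN(C(=O)OCC[Si](C)(C)C)CCCCN1
F9 | step 3 | (E)-4-acetoxycinnamic acid | CC(=O)Oc1ccc(/C=C/C(=O)O)cc1
F10 | step 3 | (E)-4-acetoxycinnamoyl chloride | CC(=O)Oc1ccc(/C=C/C(=O)Cl)cc1
F11 | step 3 | bis-O-acetate of 6 | CC(=O)Oc1ccc(cc1)/C=C/C(=O)NCCCN(C(=O)OCC[Si](C)(C)C)CCCCNC(=O)/C=C/c1ccc(OC(C)=O)cc1
F12 | step 5 | 2,2,2-trichloroethyl sulfate diester of 8 (on ring A O4) | O=C1/C=C/c2ccc(OS(=O)(=O)OCC(Cl)(Cl)Cl)c(c2)Oc2ccc(cc2)/C=C/C(=O)NCCCN(C(=O)OCC[Si](C)(C)C)CCCCN1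
F13 | step 6 | N4-unprotected macrocyclic phenol (8 without Teoc) | O=C1/C=C/c2ccc(O)c(c2)Oc2ccc(cc2)/C=C/C(=O)NCCCNCCCCN1
A1 | alternative 1 | 24-membered macrocycle with free N4 and ring A O-methoxymethyl ether (product of the acyl shift) | O=C1/C=C/c2ccc(OCOC)c(c2)Oc2ccc(cc2)/C=C/C(=O)NCCCNCCCCN1
A2 | alternative 1 | 20-membered N4-acyl lactam with a 3-aminopropyl group on N4 | O=C1/C=C/c2ccc(OCOC)c(c2)Oc2ccc(cc2)/C=C/C(=O)N(CCCN)CCCCN1
A3 | alternative 2 | N4-(2-nitrobenzenesulfonyl), O-methoxymethyl 24-membered macrocycle | O=C1/C=C/c2ccc(OCOC)c(c2)Oc2ccc(cc2)/C=C/C(=O)NCCCN(S(=O)(=O)c2ccccc2[N+](=O)[O-])CCCCN1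
A4 | alternative 2 | open-chain 4-hydroxybutyl amide with N-(3-amidopropyl) 2-nitrobenzenesulfonamide | OCCCCNC(=O)/C=C/c1ccc(OCOC)c(c1)Oc1ccc(cc1)/C=C/C(=O)NCCCNS(=O)(=O)c1ccccc1[N+](=O)[O-]
A5 | alternative 3 | N4-Teoc, O-methoxymethyl 24-membered macrocycle | O=C1/C=C/c2ccc(OCOC)c(c2)Oc2ccc(cc2)/C=C/C(=O)NCCCN(C(=O)OCC[Si](C)(C)C)CCCCN1
A6 | alternative 3 | open-chain ring B aldehyde with N1 diethylphosphonoacetamide | CCOP(=O)(OCC)CC(=O)NCCCN(C(=O)OCC[Si](C)(C)C)CCCCNC(=O)/C=C/c1ccc(OCOC)c(c1)Oc1ccc(C=O)cc1
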